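**Plan**

1. Retrosynthetic cuts (cembrane numbering, see remark): C3=C4 by macrocyclic Horner–Wadsworth–Emmons (HWE) olefination; then the lactone O–C8 bond by retro-Baeyer–Villiger to a 2,6,6-trisubstituted cyclohex-2-enone; then C8–C9 and C12–C20 together by retro-Diels–Alder, which gives enal 18 and dienol 7.
2. Enabling feature: the six carbon atoms of the seven-membered lactone (C8, C9, C10, C11, C12, C20) are a latent cyclohexene, and the ring oxygen sits between C20 and the fully substituted C8, the carbon that migrates best in a Baeyer–Villiger step.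
3. Forward order: 7 and 18 are joined by the cycloaddition (cyclohexene ring), the formyl carbon is excised and the enone conjugated, oxygen is inserted (lactone ring), and the 14-membered ring is closed last.
4. The macrocycle is not closed by the cycloaddition itself, because a chain that holds both the terminal diene and the C1–C4 dienoate is a 1,3,9-decatriene and should close a decalin instead.
5. Stereochemistry: C7 by CBS reduction; C8 in the Diels–Alder step under control of C7, retained in the oxygen insertion; C1=C2 from an (E)-enol triflate and cross-coupling; C3=C4 from the HWE step; C11=C12 from enone conjugation.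

Key step: step 12

Remark on the chemistry: cembrane numbering is used (C1 carries the isopropyl group, C4 the CO2Me group, C7 the acetate, C8 the methyl group and the lactone oxygen, C12 the lactone carbonyl C20). The phosphonate-bearing carbon of 10 and 15 to 24 is not controlled; both epimers are carried and it becomes sp2 in step 16. Compound 19 is drawn as the endo adduct; its two ring CH centres are erased in step 13. Anions made by simple deprotonation are treated as forms of the numbered compound.

**Route**

Step 1
Reactants: 1 penta-1,4-dien-3-ol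
Product: 2 (3E)-5-bromopenta-1,3-diene
Conditions: 48% aq. HBr, 0 °C
Reagents that add atoms: hydrogen bromide, Br
Why: Acid-promoted SN1-type allylic substitution, in which the doubly allylic cation from 1 is captured by bromide at its terminus to give the conjugated dienyl bromide as the favoured (E)-isomer.

Step 2
Reactants: 3 methyl 3-oxobutanoate, 2 (3E)-5-bromopenta-1,3-diene
Product: 4 methyl (6E)-3-oxonona-6,8-dienoate
Conditions: NaH, THF, 0 °C; n-BuLi, 0 °C; then 2, 0 °C to rt; aq. HCl
Reagents that add atoms: none
Why: Alkylation of the acetoacetate dianion (Weiler alkylation), in which the more reactive terminal carbanion displaces the primary allylic bromide by SN2 so that the diene geometry is kept.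

Step 3
Reactants: 4 methyl (6E)-3-oxonona-6,8-dienoate
Product: 5 methyl (2E,6E)-3-(trifluoromethanesulfonyloxy)nona-2,6,8-trienoate
Conditions: Tf2O, aq. Me4NOH, toluene, 5 °C
Reagents that add atoms: trifluoromethanesulfonic anhydride, O=S(=O)(OS(=O)(=O)C(F)(F)F)C(F)(F)F
Why: O-Triflation of the β-keto ester enolate under biphasic conditions, where the non-coordinating Me4N+ counter-ion lets the open (non-chelated) enolate react and should place the triflate trans to the ester (stereodivergent enol triflate formation).

Step 4
Reactants: 5 methyl (2E,6E)-3-(trifluoromethanesulfonyloxy)nona-2,6,8-trienoate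
Product: 6 methyl (2E,6E)-3-(propan-2-yl)nona-2,6,8-trienoate
Conditions: i-PrMgCl, Fe(acac)3 (5 mol%), THF/NMP, −30 °C
Reagents that add atoms: isopropylmagnesium chloride, CC(C)[Mg]Cl
Why: Iron-catalysed Kumada-type cross-coupling of the enol triflate with the alkyl Grignard reagent, which is faster than addition to the ester and retains the alkene geometry, so the isopropyl group should end trans to the ester.

Step 5
Reactants: 6 methyl (2E,6E)-3-(propan-2-yl)nona-2,6,8-trienoate
Product: 7 (2E,6E)-3-(propan-2-yl)nona-2,6,8-trien-1-ol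
Conditions: i-Bu2AlH, CH2Cl2, −78 °C; aq. sodium potassium tartrate
Reagents that add atoms: none
Why: 1,2-Reduction of the conjugated ester to the allylic alcohol by the aluminium hydride, which leaves the alkenes untouched.

Step 6
Reactants: 8 trimethyl phosphonoacetate, 9 N-methoxy-N-methylprop-2-enamide
Product: 10 methyl 2-(dimethoxyphosphoryl)-5-[methoxy(methyl)amino]-5-oxopentanoate
Conditions: DBU (10 mol%), MeCN, rt, 8 in excess
Reagents that add atoms: none
Why: Base-catalysed Michael addition of the phosphonate-stabilised carbanion of 8 to the acrylamide, with excess 8 suppressing double addition.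

Step 7
Reactants: 11 1,1-diethoxybut-2-yne
Product: 13 (2E)-1,1-diethoxy-3-iodobut-2-ene, via alkenylzirconocene chloride 12 (not isolated)
Conditions: Cp2Zr(H)Cl, THF, 50 °C; then I2, 0 °C
Reagents that add atoms: iodine, II
Why: Hydrozirconation then iodinolysis, in which syn addition of Zr–H places zirconium on the less hindered, methyl-bearing alkyne carbon (thermodynamic control with excess reagent) and iodine replaces zirconium with retention, fixing the (E)-geometry of the future dienophile.

Step 8
Reactants: 13 (2E)-1,1-diethoxy-3-iodobut-2-ene, 10 methyl 2-(dimethoxyphosphoryl)-5-[methoxy(methyl)amino]-5-oxopentanoate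
Product: 15 methyl (6E)-2-(dimethoxyphosphoryl)-8,8-diethoxy-6-methyl-5-oxooct-6-enoate, via alkenyllithium 14 (not isolated)
Conditions: 13, t-BuLi (2 equiv), Et2O, −78 °C; added to 10 pre-treated with NaH (1 equiv), THF, −78 °C; AcOH quench
Reagents that add atoms: none
Why: Iodine–lithium exchange with retention followed by acylation of the alkenyllithium by the Weinreb amide, whose chelated tetrahedral intermediate prevents over-addition, while the acidic phosphonoacetate C–H is masked beforehand as its sodium salt.

Step 9
Reactants: 15 methyl (6E)-2-(dimethoxyphosphoryl)-8,8-diethoxy-6-methyl-5-oxooct-6-enoate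
Product: 16 methyl (5R,6E)-2-(dimethoxyphosphoryl)-8,8-diethoxy-5-hydroxy-6-methyloct-6-enoate
Conditions: (S)-Me-CBS (20 mol%), catecholborane, toluene, −78 °C; MeOH, aq. NaHCO3
Reagents that add atoms: none
Why: Corey–Bakshi–Shibata reduction, in which the (S)-oxazaborolidine binds the ketone with the larger α-methylalkenyl group away from the catalyst and should deliver hydride to the face that gives the (5R)-allylic alcohol (the sense known for aryl and alkenyl ketones), so C7 of the target is set by the reagent.

Step 10
Reactants: 16 methyl (5R,6E)-2-(dimethoxyphosphoryl)-8,8-diethoxy-5-hydroxy-6-methyloct-6-enoate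
Product: 17 methyl (5R,6E)-5-(acetyloxy)-2-(dimethoxyphosphoryl)-8,8-diethoxy-6-methyloct-6-enoate
Conditions: Ac2O, pyridine, DMAP (cat.), CH2Cl2, 0 °C to rt
Reagents that add atoms: acetic anhydride, CC(=O)OC(C)=O
Why: DMAP-catalysed acylation of the secondary alcohol, which installs the acetate of the target without touching the stereocentre.

Step 11
Reactants: 17 methyl (5R,6E)-5-(acetyloxy)-2-(dimethoxyphosphoryl)-8,8-diethoxy-6-methyloct-6-enoate
Product: 18 methyl (5R,6E)-5-(acetyloxy)-2-(dimethoxyphosphoryl)-6-methyl-8-oxooct-6-enoate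
Conditions: PPTS (cat.), acetone/H2O, rt
Reagents that add atoms: water, O
Why: Acid-catalysed hydrolysis of the α,β-unsaturated acetal through the stabilised alkoxy-allyl cation, far faster than cleavage of the esters, should release the (E)-enal.

Step 12
Reactants: 18 methyl (5R,6E)-5-(acetyloxy)-2-(dimethoxyphosphoryl)-6-methyl-8-oxooct-6-enoate, 7 (2E,6E)-3-(propan-2-yl)nona-2,6,8-trien-1-ol
Product: 19 methyl (5R)-5-(acetyloxy)-2-(dimethoxyphosphoryl)-5-{(1R,5R,6R)-6-formyl-5-[(3E)-5-hydroxy-3-(propan-2-yl)pent-3-en-1-yl]-1-methylcyclohex-3-en-1-yl}pentanoate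
Conditions: Me2AlCl (4 equiv), 7 (1.5 equiv), CH2Cl2, −78 to −20 °C; aq. sodium potassium tartrate
Reagents that add atoms: none
Why: Lewis-acid-promoted intermolecular [4+2] cycloaddition of normal electron demand between the Me2AlCl-complexed β,β-disubstituted enal and the (E)-1-substituted butadiene unit of 7, concerted but asynchronous, with the bond from the free diene CH2 to the enal β-carbon (C8–C9) leading and the bond from the substituted diene terminus to the enal α-carbon (C12–C20) following. The closest known reaction type is the AlCl3-promoted Diels–Alder reaction of penta-1,3-diene with mesityl oxide used for δ-damascone, which pairs a 1-alkyl diene with a β,β-dialkyl acceptor in the same "ortho" sense. One ring is closed, the cyclohexene, by suprafacial addition on both components. The new quaternary stereocentre (C8) should be controlled by the adjacent acetoxy-bearing carbon through a Felkin–Anh-type arrangement (C–OAc bond anti to the incoming diene, the carbinol hydrogen next to the vinylic methyl group, the chain over the double bond); the two other new stereocentres are erased in step 13. The step needs regioselectivity, secured by the polarity of the complexed enal and by sterics (the unhindered CH2 terminus meets the hindered β-carbon), and chemoselectivity, secured because 7 holds no other 1,3-diene and the enal is the only Lewis-acid-activated acceptor; the hydroxyl group of 7 is carried as its aluminium alkoxide.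

Step 13
Reactants: 19 methyl (5R)-5-(acetyloxy)-2-(dimethoxyphosphoryl)-5-{(1R,5R,6R)-6-formyl-5-[(3E)-5-hydroxy-3-(propan-2-yl)pent-3-en-1-yl]-1-methylcyclohex-3-en-1-yl}pentanoate
Product: 22 methyl (5R)-5-(acetyloxy)-2-(dimethoxyphosphoryl)-5-{(1S)-3-[(3E)-5-hydroxy-3-(propan-2-yl)pent-3-en-1-yl]-1-methyl-2-oxocyclohex-3-en-1-yl}pentanoate, via enamine 20 (not isolated), via nonconjugated enone 21 (not isolated)
Conditions: pyrrolidine, 4 Å MS, CH2Cl2, rt; then O2, hν, tetraphenylporphyrin (cat.), −78 °C; then DABCO, rt
Reagents that add atoms: dioxygen, O=O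
Why: Oxidative deformylation through the enamine, in which singlet oxygen adds [2+2] to the electron-rich enamine C=C much faster than it reacts with the other alkenes, the dioxetane cleaves to the ring ketone and a formamide, and the mild base moves the β,γ-double bond into conjugation through the only enolisable position (the other α-carbon is quaternary).

Step 14
Reactants: 22 methyl (5R)-5-(acetyloxy)-2-(dimethoxyphosphoryl)-5-{(1S)-3-[(3E)-5-hydroxy-3-(propan-2-yl)pent-3-en-1-yl]-1-methyl-2-oxocyclohex-3-en-1-yl}pentanoate
Product: 23 methyl (5R)-5-(acetyloxy)-2-(dimethoxyphosphoryl)-5-{(2S)-6-[(3E)-5-hydroxy-3-(propan-2-yl)pent-3-en-1-yl]-2-methyl-7-oxo-2,3,4,7-tetrahydrooxepin-2-yl}pentanoate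
Conditions: (Me3SiO)2, SnCl4 (cat.), trans-cyclohexane-1,2-diamine (cat.), 4 Å MS, CH2Cl2, rt
Reagents that add atoms: bis(trimethylsilyl) peroxide, C[Si](C)(C)OO[Si](C)(C)C
Why: Baeyer–Villiger oxidation, in which the silyl peroxide adds to the Lewis-acid-activated ketone and, in the Criegee intermediate, the fully substituted carbon should migrate in preference to the alkenyl carbon and with retention, giving the seven-membered α,β-unsaturated lactone with the C8 configuration intact, while this peroxide does not epoxidise alkenes.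

Step 15
Reactants: 23 methyl (5R)-5-(acetyloxy)-2-(dimethoxyphosphoryl)-5-{(2S)-6-[(3E)-5-hydroxy-3-(propan-2-yl)pent-3-en-1-yl]-2-methyl-7-oxo-2,3,4,7-tetrahydrooxepin-2-yl}pentanoate
Product: 24 methyl (5R)-5-(acetyloxy)-2-(dimethoxyphosphoryl)-5-{(2S)-2-methyl-7-oxo-6-[(3E)-5-oxo-3-(propan-2-yl)pent-3-en-1-yl]-2,3,4,7-tetrahydrooxepin-2-yl}pentanoate
Conditions: MnO2, CH2Cl2, rt
Reagents that add atoms: none
Why: Allylic oxidation by MnO2, which should convert only the allylic alcohol into the enal and keep the alkene geometry.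

Step 16
Reactants: 24 methyl (5R)-5-(acetyloxy)-2-(dimethoxyphosphoryl)-5-{(2S)-2-methyl-7-oxo-6-[(3E)-5-oxo-3-(propan-2-yl)pent-3-en-1-yl]-2,3,4,7-tetrahydrooxepin-2-yl}pentanoate
Product: 25 Sarcrassin D
Conditions: LiCl, DBU, MeCN, rt, high dilution (1 mM, syringe pump)
Reagents that add atoms: none
Why: Intramolecular Horner–Wadsworth–Emmons olefination under Masamune–Roush conditions closes the 14-membered ring, and reversible addition with elimination through the less crowded oxaphosphetane should give the trisubstituted enoate with the ester trans to the dienyl carbon, as in intermolecular reactions of α-alkyl phosphonoacetates with enals.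

**Compound list**

1 | penta-1,4-dien-3-ol | C=CC(O)C=C | starting material
2 | (3E)-5-bromopenta-1,3-diene | BrC/C=C/C=C | intermediate
3 | methyl 3-oxobutanoate (methyl acetoacetate) | COC(=O)CC(C)=O | starting material
4 | methyl (6E)-3-oxonona-6,8-dienoate | COC(=O)CC(=O)CC/C=C/C=C | intermediate
5 | methyl (2E,6E)-3-(trifluoromethanesulfonyloxy)nona-2,6,8-trienoate | COC(=O)/C=C(/OS(=O)(=O)C(F)(F)F)CC/C=C/C=C | intermediate
6 | methyl (2E,6E)-3-(propan-2-yl)nona-2,6,8-trienoate | COC(=O)/C=C(/C(C)C)CC/C=C/C=C | intermediate
7 | (2E,6E)-3-(propan-2-yl)nona-2,6,8-trien-1-ol | OC/C=C(/C(C)C)CC/C=C/C=C | intermediate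
8 | trimethyl phosphonoacetate | COC(=O)CP(=O)(OC)OC | starting material
9 | N-methoxy-N-methylprop-2-enamide | C=CC(=O)N(C)OC | starting material
10 | methyl 2-(dimethoxyphosphoryl)-5-[methoxy(methyl)amino]-5-oxopentanoate (racemic) | COC(=O)C(CCC(=O)N(C)OC)P(=O)(OC)OC | intermediate
11 | 1,1-diethoxybut-2-yne | CC#CC(OCC)OCC | starting material
12 | chlorobis(cyclopentadienyl)(4,4-diethoxybut-2-en-2-yl)zirconium, zirconium trans to the acetal carbon | CCOC(OCC)/C=C(/[Zr](Cl)(C1C=CC=C1)C1C=CC=C1)C | intermediate
13 | (2E)-1,1-diethoxy-3-iodobut-2-ene | CCOC(OCC)/C=C(/I)C | intermediate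
14 | (4,4-diethoxybut-2-en-2-yl)lithium, lithium trans to the acetal carbon | CCOC(OCC)/C=C(/[Li])C | intermediate
15 | methyl (6E)-2-(dimethoxyphosphoryl)-8,8-diethoxy-6-methyl-5-oxooct-6-enoate | COC(=O)C(CCC(=O)/C(C)=C/C(OCC)OCC)P(=O)(OC)OC | intermediate
16 | methyl (5R,6E)-2-(dimethoxyphosphoryl)-8,8-diethoxy-5-hydroxy-6-methyloct-6-enoate | COC(=O)C(CC[C@@H](O)/C(C)=C/C(OCC)OCC)P(=O)(OC)OC | intermediate
17 | methyl (5R,6E)-5-(acetyloxy)-2-(dimethoxyphosphoryl)-8,8-diethoxy-6-methyloct-6-enoate | COC(=O)C(CC[C@@H](OC(C)=O)/C(C)=C/C(OCC)OCC)P(=O)(OC)OC | intermediate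
18 | methyl (5R,6E)-5-(acetyloxy)-2-(dimethoxyphosphoryl)-6-methyl-8-oxooct-6-enoate | COC(=O)C(CC[C@@H](OC(C)=O)/C(C)=C/C=O)P(=O)(OC)OC | intermediate
19 | methyl (5R)-5-(acetyloxy)-2-(dimethoxyphosphoryl)-5-{(1R,5R,6R)-6-formyl-5-[(3E)-5-hydroxy-3-(propan-2-yl)pent-3-en-1-yl]-1-methylcyclohex-3-en-1-yl}pentanoate (endo adduct) | COC(=O)C(CC[C@@H](OC(C)=O)[C@]1(C)CC=C[C@@H](CC/C(C(C)C)=C\CO)[C@H]1C=O)P(=O)(OC)OC | intermediate
20 | methyl (5R)-5-(acetyloxy)-2-(dimethoxyphosphoryl)-5-{(1R,5R)-5-[(3E)-5-hydroxy-3-(propan-2-yl)pent-3-en-1-yl]-1-methyl-6-(pyrrolidin-1-ylmethylidene)cyclohex-3-en-1-yl}pentanoate | COC(=O)C(CC[C@@H](OC(C)=O)[C@]1(C)CC=C[C@@H](CC/C(C(C)C)=C\CO)C1=CN2CCCC2)P(=O)(OC)OC | intermediate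
21 | methyl (5R)-5-(acetyloxy)-2-(dimethoxyphosphoryl)-5-{(1S,3R)-3-[(3E)-5-hydroxy-3-(propan-2-yl)pent-3-en-1-yl]-1-methyl-2-oxocyclohex-4-en-1-yl}pentanoate | COC(=O)C(CC[C@@H](OC(C)=O)[C@]1(C)CC=C[C@@H](CC/C(C(C)C)=C\CO)C1=O)P(=O)(OC)OC | intermediate
22 | methyl (5R)-5-(acetyloxy)-2-(dimethoxyphosphoryl)-5-{(1S)-3-[(3E)-5-hydroxy-3-(propan-2-yl)pent-3-en-1-yl]-1-methyl-2-oxocyclohex-3-en-1-yl}pentanoate | COC(=O)C(CC[C@@H](OC(C)=O)[C@]1(C)CCC=C(CC/C(C(C)C)=C\CO)C1=O)P(=O)(OC)OC | intermediate
23 | methyl (5R)-5-(acetyloxy)-2-(dimethoxyphosphoryl)-5-{(2S)-6-[(3E)-5-hydroxy-3-(propan-2-yl)pent-3-en-1-yl]-2-methyl-7-oxo-2,3,4,7-tetrahydrooxepin-2-yl}pentanoate | COC(=O)C(CC[C@@H](OC(C)=O)[C@]1(C)CCC=C(CC/C(C(C)C)=C\CO)C(=O)O1)P(=O)(OC)OC | intermediate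
24 | methyl (5R)-5-(acetyloxy)-2-(dimethoxyphosphoryl)-5-{(2S)-2-methyl-7-oxo-6-[(3E)-5-oxo-3-(propan-2-yl)pent-3-en-1-yl]-2,3,4,7-tetrahydrooxepin-2-yl}pentanoate | COC(=O)C(CC[C@@H](OC(C)=O)[C@]1(C)CCC=C(CC/C(C(C)C)=C\C=O)C(=O)O1)P(=O)(OC)OC | intermediate
25 | Sarcrassin D | COC(=O)/C1=C/C=C(/C(C)C)CCC2=CCC[C@](C)(OC2=O)[C@H](OC(C)=O)CC1 | target

**Step count and risks**

Total step count: 16. Longest linear sequence: 10 steps (steps 1 to 5 and 12 to 16; the branch through steps 7 to 11 and 12 to 16 is equally long).

Steps most likely to fail: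

Step 12. The hindered β,β-disubstituted enal may add too slowly, so that Lewis-acid-induced side reactions take over (carbonyl-ene reaction with the trisubstituted alkene of 7, ionisation of its allylic C–O bond), and the acetoxy stereocentre may discriminate the two enal faces incompletely. Fallback, an ionic Diels–Alder reaction with a cationic dienophile: it sets out from acetal 17 and dienol 7. Dienol 7 is silylated (TBSCl, imidazole) to tert-butyl(dimethyl){[(2E,6E)-3-(propan-2-yl)nona-2,6,8-trien-1-yl]oxy}silane F1. Acetal 17 and F1 are treated with catalytic Me3SiOTf in CH2Cl2 at −78 °C; the alkoxy-allyl cation formed from the acetal is a much stronger dienophile of the same polarity and should give methyl (5R)-5-(acetyloxy)-5-[(1R,5R,6R)-5-[(3E)-5-{[tert-butyl(dimethyl)silyl]oxy}-3-(propan-2-yl)pent-3-en-1-yl]-6-(diethoxymethyl)-1-methylcyclohex-3-en-1-yl]-2-(dimethoxyphosphoryl)pentanoate F2. Aqueous acid (AcOH/THF/H2O) then removes the acetal and the silyl ether, and the route is rejoined at 19.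

Step 13. Enamine formation at the crowded aldehyde may be slow, so that the amine promotes condensation of the phosphonoacetate with the aldehyde instead, or singlet oxygen is consumed in an ene reaction of the trisubstituted alkene. Fallback, deformylation through the copper enolate and not through an enamine: it sets out from 19, which is treated with Cu(OAc)2 (cat.), 2,2'-bipyridine, DABCO and O2 in DMF at 40 °C. The α-hydroperoxy aldehyde fragments to the ketone and formic acid, the base conjugates the enone in the same flask (through 21), and the route is rejoined at 22. No amine condensation, light or singlet oxygen is needed, and no new compound is made (F0).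

Step 14. Addition of the peroxide to the hindered, conjugated ketone may be slow, and migration of the alkenyl carbon (enol lactone) or oxidation elsewhere may compete. Fallback, oxygen insertion before conjugation: it sets out from 21, isolated by leaving out DABCO in step 13. The non-conjugated, more electrophilic ketone is oxidised with the same silyl peroxide; the quaternary carbon should migrate in preference to the secondary ring carbon and give methyl (5R)-5-(acetyloxy)-2-(dimethoxyphosphoryl)-5-{(2S,6R)-6-[(3E)-5-hydroxy-3-(propan-2-yl)pent-3-en-1-yl]-2-methyl-7-oxo-2,3,6,7-tetrahydrooxepin-2-yl}pentanoate F3. DABCO then moves the double bond into conjugation with the lactone carbonyl, and the route is rejoined at 23.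

Further compounds
F1 | step 12 | tert-butyl(dimethyl){[(2E,6E)-3-(propan-2-yl)nona-2,6,8-trien-1-yl]oxy}silane | CC(C)(C)[Si](C)(C)OC/C=C(/C(C)C)CC/C=C/C=C
F2 | step 12 | methyl (5R)-5-(acetyloxy)-5-[(1R,5R,6R)-5-[(3E)-5-{[tert-butyl(dimethyl)silyl]oxy}-3-(propan-2-yl)pent-3-en-1-yl]-6-(diethoxymethyl)-1-methylcyclohex-3-en-1-yl]-2-(dimethoxyphosphoryl)pentanoate | COC(=O)C(CC[C@@H](OC(C)=O)[C@]1(C)CC=C[C@@H](CC/C(C(C)C)=C\CO[Si](C)(C)C(C)(C)C)[C@H]1C(OCC)OCC)P(=O)(OC)OC
F0 | step 13 | none | none
F3 | step 14 | methyl (5R)-5-(acetyloxy)-2-(dimethoxyphosphoryl)-5-{(2S,6R)-6-[(3E)-5-hydroxy-3-(propan-2-yl)pent-3-en-1-yl]-2-methyl-7-oxo-2,3,6,7-tetrahydrooxepin-2-yl}pentanoate | COC(=O)C(CC[C@@H](OC(C)=O)[C@]1(C)CC=C[C@@H](CC/C(C(C)C)=C\CO)C(=O)O1)P(=O)(OC)OC
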